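I was to read this flask at 10 h, 5.00 times as late as the last reading of its run so far, so the question was how many lifetimes of Z pass by then.

| flask | Z | J | remark | time | volume of the second phase over the first |
|---|---|---|---|---|---|
| south-east | 0.050 M | 0.10 M | the very flask that is asked about, followed so far |  |  |
| flask | 0.050 M | 0.100 M |  | 10 h | 0.50 |

south-east run (percent of the Z charged): time / min: G / % = 8.00: 0.4; 15.0: 0.4; 25.0: 0.3; 40.0: 0; 60.0: 1.6; 120: 4.9

(readings scatter by 0.5 percentage points)

* amount of G at 10 h, in percent of the Z charged
* the change that raises the amount of G at 10 h, in percent of the Z charged most ("none" if none brings more than 2 percentage points) (gamma / eta / none)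
* amount of G at 10 h, in percent of the Z charged, after gamma

- gamma: doubling the amount of J, all else as stated
- eta: doubling the transfer coefficient of J, all else as stated

- in the second phase: J; everything else is in the first
- charges count per volume of the first phase; a concentration in a rate is the amount of a species over the volume of its own phase; every rate counts per litre of the first phase
- the earlier runs were read with a standard deviation of 0.5 percentage points
- the earlier runs hold the two phases in the same ratio of volumes as the flask asked about

I counted these lifetimes as N, the natural logarithm of the charge over the Z left, and built the flask up one process at a time. With the main step alone, Z meeting reagent at a steady level, the loss of Z is pseudo-first-order and N grows in proportion to time. The last two readings gave a slope of 0.0330 /h, so this count gave N = 0.330 at 10 h and G 28.1%. But that picture starts G at once, and the reading at 40.0 min was 0%.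

Next I added the passage of J into the first phase. While J enters at a steady pace, the reagent there grows with time, so N grows with the square of time: N = (t/T)². The last reading gave T = 9.04 h, the square-law time, in which Z spends one lifetime at the opening pace. This gave 1.22% at 60.0 min against the reading 1.6%, a gap smaller than the scatter, and N = 1.23 at 10 h.

Last came the slowing of that passage as the first phase fills, for which I had no reading beyond 120 min. I took the geometric mean of the two counts, N = 0.636, which gave 47.0% of G. Doubling J doubles both counts, so N doubled and G came to 72.0%. Doubling the transfer coefficient doubles the square-law count and leaves the steady one as it was, which gave 59.3%, so I chose gamma, which gave more than eta.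

The forecast gave 29%, lower than my figure, chose gamma, and gave 48% after it, on this ground: “With first-order loss of Z at about 0.033 /h over 9.5 h, G is about 27–30 %.”

    D ⇌ J, rate k1*([D] - [J]/K1) per volume of the first phase (partition coefficient = 0.970, kL = 0.00200 /min)
    D + G → L (k = 0.00740 /M/min)
    Z + D → G (k = 0.0230 /M/min)

The flask held 39.0% of G at 10 h, and gamma was best, gaining 16 percentage points against 4.1 points for eta, to reach 55.1%. At that time G was made 4.54 times faster than it was used up, each step taken net. With 57.0% of Z left, N was 0.562, which is 0.459 of the square-law count from T. The same flask read at 15 h held 41.7% of Z, so N was 0.875 against 2.76 from T, a share of 0.317.

All runs are calculated on assumed constants; noise was put on by code.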